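**Plan**

1. Retrosynthesis: the cross-conjugated dienone (quinone methide) ring is cut at two opposite ring bonds, carbonyl carbon to one α-CH and the ring carbon bearing the exocyclic double bond to the CH on the other side. This leaves a 1,1-diarylbuta-1,3-diene (13) and a three-carbon acyl/β-electrophile, (E)-3-chloroacryloyl chloride (15).
2. Diene 13 goes back by dehydration and allylation to diaryl ketone 11, then to aldehyde 7 and an aryllithium. Ring A of 7 comes from 2-bromo-4-chlorotoluene by formylation between the halogens, Sonogashira coupling at C–Br and Suzuki coupling at C–Cl.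
3. Forward: ring A is dressed first (formyl, alkyne, aryl), the exocyclic carbon then receives its first para-oxygenated ring and the butadienyl arm, and the second para-oxygenated ring is built last from the diene carbons and 15, in one flask that also removes all silyl groups.
4. Enabling feature: the para-oxygenated benzene ring on the exocyclic carbon. Its oxygen is conjugated through that ring and the exocyclic carbon with the diene carbons, so the diene terminus takes up the acyl carbon and the internal diene carbon then closes on the β-carbon. The two oxygenated rings on the exocyclic carbon are interchanged by a proton shift, so a new phenol ring beside a quinone methide in the old ring is the target itself.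
5. Stereochemistry: the target has no stereocentre and no stereogenic double bond (the exocyclic alkene carries a symmetric ring). Racemic carbinols 10 and 12 and the E/Z mixtures 13 and 16 lose their stereo-elements on the way.

Key step: step 9

Remark: the quinone methide ring and the para-hydroxyphenyl ring on the exocyclic carbon are degenerate tautomers, so the target is drawn with the quinone methide on the newly built ring. TBS = tert-butyldimethylsilyl; "biaryl" below = 4'-(TBSO)-3-{[4-(TBSO)phenyl]ethynyl}-4-methylbiphenyl-2-yl.

**Step 1**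
Reactants: 1 2-bromo-4-chlorotoluene
Product: 3 2-bromo-6-chloro-3-methylbenzaldehyde, via aryllithium 2 (not isolated)
Conditions: LDA (1.05 equiv), THF, −78 °C; DMF, −78 → 0 °C; 1 M aq. HCl
Reagents that add atoms: N,N-dimethylformamide (DMF), CN(C)C=O
Why: The ring hydrogen flanked by bromine and chlorine is the most acidic one, so deprotonative ortho-metalation with the amide base and formylation of aryllithium 2 with DMF should place the aldehyde between the halogens, the low temperature suppressing aryne formation.

**Step 2**
Reactants: 3 2-bromo-6-chloro-3-methylbenzaldehyde; 4 tert-butyl(4-ethynylphenoxy)dimethylsilane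
Product: 5 2-{[4-(TBSO)phenyl]ethynyl}-6-chloro-3-methylbenzaldehyde
Conditions: PdCl2(PPh3)2 (3 mol %), CuI (5 mol %), Et3N, THF, 60 °C
Reagents that add atoms: none
Why: Sonogashira coupling, in which zerovalent palladium inserts into the C–Br bond (activated by the ortho formyl group) far faster than into C–Cl, so the alkyne should enter only next to the methyl group.

**Step 3**
Reactants: 5 2-{[4-(TBSO)phenyl]ethynyl}-6-chloro-3-methylbenzaldehyde; 6 [4-(TBSO)phenyl]boronic acid
Product: 7 4'-(TBSO)-3-{[4-(TBSO)phenyl]ethynyl}-4-methylbiphenyl-2-carbaldehyde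
Conditions: Pd(OAc)2 (2 mol %), SPhos (4 mol %), K3PO4 (2 equiv), toluene, 100 °C
Reagents that add atoms: none
Why: Suzuki–Miyaura coupling of an aryl chloride activated by its ortho formyl group, for which a dialkylbiarylphosphine ligand with K3PO4 in toluene is a standard system that aryl silyl ethers should tolerate.

**Step 4**
Reactants: 7 4'-(TBSO)-3-{[4-(TBSO)phenyl]ethynyl}-4-methylbiphenyl-2-carbaldehyde; 8 (4-bromophenoxy)(tert-butyl)dimethylsilane
Product: 10 rac-(biaryl)[4-(TBSO)phenyl]methanol, via aryllithium 9 (not isolated)
Conditions: 8, n-BuLi, THF, −78 °C; then 7, −78 → 0 °C; sat. aq. NH4Cl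
Reagents that add atoms: none
Why: Bromine–lithium exchange followed by 1,2-addition of the aryllithium to the aldehyde, giving the carbinol as a racemate whose stereocentre is removed in step 5.

**Step 5**
Reactants: 10 rac-(biaryl)[4-(TBSO)phenyl]methanol
Product: 11 (biaryl)[4-(TBSO)phenyl]methanone
Conditions: Dess–Martin periodinane (1.3 equiv), CH2Cl2, 0 °C → rt
Reagents that add atoms: none
Why: Dess–Martin oxidation of a doubly benzylic secondary alcohol is fast under neutral conditions that leave the alkyne and the silyl ethers untouched.

**Step 6**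
Reactants: 11 (biaryl)[4-(TBSO)phenyl]methanone
Product: 12 rac-1-(biaryl)-1-[4-(TBSO)phenyl]but-3-en-1-ol
Conditions: allylmagnesium bromide (1.5 equiv), THF, 0 °C; sat. aq. NH4Cl
Reagents that add atoms: allylmagnesium bromide, C=CC[Mg]Br
Why: Grignard allylation through a six-membered transition state adds even to strongly hindered diaryl ketones, giving a racemic tertiary carbinol whose stereocentre disappears in step 7.

**Step 7**
Reactants: 12 rac-1-(biaryl)-1-[4-(TBSO)phenyl]but-3-en-1-ol
Product: 13 1-(biaryl)-1-[4-(TBSO)phenyl]buta-1,3-diene (E/Z mixture)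
Conditions: PPTS (10 mol %), 4 Å molecular sieves, toluene, 60 °C
Reagents that add atoms: none
Why: Acid-catalysed E1 dehydration through a diarylcarbenium ion stabilised by the para-silyloxy ring, with proton loss from the allylic CH2 to the conjugated diene, both alkene geometries being usable in step 9.

**Step 8**
Reactants: 14 (E)-3-chloroacrylic acid
Product: 15 (E)-3-chloroacryloyl chloride
Conditions: (COCl)2 (1.2 equiv), DMF (cat.), CH2Cl2, 0 °C → rt; volatiles removed, used crude
Reagents that add atoms: oxalyl chloride, O=C(Cl)C(Cl)=O
Why: Acid chloride formation through the chloroiminium (Vilsmeier-type) activation of the carboxylic acid, a standard reaction that leaves the chloroalkene intact.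

**Step 9**
Reactants: 13 1-(biaryl)-1-[4-(TBSO)phenyl]buta-1,3-diene; 15 (E)-3-chloroacryloyl chloride
Product: 18 selaginellin U, via chlorotrienone 16 (not isolated), via cyclohexadienone 17 (not isolated)
Conditions: 15 (1.0 equiv), ZnCl2 (20 mol %, in Et2O), 2,6-di-tert-butyl-4-methylpyridine (1.2 equiv), CH2Cl2, −40 → 0 °C; then THF (to 0.01 M), Bu4NF (TBAF, 5 equiv, dried), −20 °C → rt; 1 M aq. HCl to pH 5
Reagents that add atoms: none
Why: Proposed new method: acid chloride 15, activated by ZnCl2, should acylate the terminal CH2 of diene 13, because only attack there gives a cation delocalised over the allyl unit, the exocyclic carbon and its para-silyloxyphenyl ring, and proton loss to the hindered pyridine gives chlorotrienone 16 (closest known types: Kondakov/Friedel–Crafts acylation of 1,1-diarylethylenes and acylation of silyl dienol ethers). Fluoride then frees the para-phenoxide on the exocyclic carbon, whose oxygen is conjugated through its ring and the exocyclic carbon with the dienone, so that in the quinone methide/dienolate resonance form the chain is an oxido-hexatriene. The new six-membered carbocycle closes between the carbon next to the exocyclic carbon and the chlorine-bearing carbon by a 6-endo-trig vinylogous Michael addition, equally a disrotatory oxyanion-accelerated 6π electrocyclisation (closest known types: para-alkylative dearomatisation of phenoxides and electrocyclisation of oxido-trienes), and E1cB loss of chloride gives cyclohexadienone 17. Proton shift from the ring CH of 17 to oxygen aromatises the new ring and leaves the old one as the quinone methide, which is the target because the two rings are degenerate tautomers, while the same fluoride frees the two spectator phenols. No stereocentre is formed, and the cis enone geometry needed for closure is reached through the delocalised anion, in which that double bond has partial single-bond character. The selectivity needed is regiochemical (acyl carbon to the diene terminus, β-carbon to the internal carbon, giving the para- and not the ortho-oxygenated ring) and chemoselective (diene before alkyne and arenes); the first is secured by the order of events, since the acylium is taken up only at the terminus and the later closure is fixed by ring size, the second by the much higher π-nucleophilicity of the donor-substituted diene at low temperature.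

**Compound list**

1 | 2-bromo-4-chlorotoluene | Cc1ccc(Cl)cc1Br | starting material
2 | (2-bromo-6-chloro-3-methylphenyl)lithium | Cc1ccc(Cl)c([Li])c1Br | intermediate (not isolated)
3 | 2-bromo-6-chloro-3-methylbenzaldehyde | Cc1ccc(Cl)c(C=O)c1Br | intermediate
4 | tert-butyl(4-ethynylphenoxy)dimethylsilane | C#Cc1ccc(O[Si](C)(C)C(C)(C)C)cc1 | starting material
5 | 2-{[4-(tert-butyldimethylsilyloxy)phenyl]ethynyl}-6-chloro-3-methylbenzaldehyde | Cc1ccc(Cl)c(C=O)c1C#Cc1ccc(O[Si](C)(C)C(C)(C)C)cc1 | intermediate
6 | [4-(tert-butyldimethylsilyloxy)phenyl]boronic acid | OB(O)c1ccc(O[Si](C)(C)C(C)(C)C)cc1 | starting material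
7 | 4'-(tert-butyldimethylsilyloxy)-3-{[4-(tert-butyldimethylsilyloxy)phenyl]ethynyl}-4-methylbiphenyl-2-carbaldehyde | Cc1ccc(-c2ccc(O[Si](C)(C)C(C)(C)C)cc2)c(C=O)c1C#Cc1ccc(O[Si](C)(C)C(C)(C)C)cc1 | intermediate
8 | (4-bromophenoxy)(tert-butyl)dimethylsilane | Brc1ccc(O[Si](C)(C)C(C)(C)C)cc1 | starting material
9 | [4-(tert-butyldimethylsilyloxy)phenyl]lithium | [Li]c1ccc(O[Si](C)(C)C(C)(C)C)cc1 | intermediate (not isolated)
10 | rac-(biaryl)[4-(tert-butyldimethylsilyloxy)phenyl]methanol | Cc1ccc(-c2ccc(O[Si](C)(C)C(C)(C)C)cc2)c(C(O)c2ccc(O[Si](C)(C)C(C)(C)C)cc2)c1C#Cc1ccc(O[Si](C)(C)C(C)(C)C)cc1 | intermediate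
11 | (biaryl)[4-(tert-butyldimethylsilyloxy)phenyl]methanone | Cc1ccc(-c2ccc(O[Si](C)(C)C(C)(C)C)cc2)c(C(=O)c2ccc(O[Si](C)(C)C(C)(C)C)cc2)c1C#Cc1ccc(O[Si](C)(C)C(C)(C)C)cc1 | intermediate
12 | rac-1-(biaryl)-1-[4-(tert-butyldimethylsilyloxy)phenyl]but-3-en-1-ol | Cc1ccc(-c2ccc(O[Si](C)(C)C(C)(C)C)cc2)c(C(O)(CC=C)c2ccc(O[Si](C)(C)C(C)(C)C)cc2)c1C#Cc1ccc(O[Si](C)(C)C(C)(C)C)cc1 | intermediate
13 | 1-(biaryl)-1-[4-(tert-butyldimethylsilyloxy)phenyl]buta-1,3-diene, E/Z mixture at the trisubstituted double bond | Cc1ccc(-c2ccc(O[Si](C)(C)C(C)(C)C)cc2)c(C(=CC=C)c2ccc(O[Si](C)(C)C(C)(C)C)cc2)c1C#Cc1ccc(O[Si](C)(C)C(C)(C)C)cc1 | intermediate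
14 | (E)-3-chloroacrylic acid | OC(=O)/C=C/Cl | starting material
15 | (E)-3-chloroacryloyl chloride | O=C(Cl)/C=C/Cl | intermediate
16 | (1E)-1-chloro-7-(biaryl)-7-[4-(tert-butyldimethylsilyloxy)phenyl]hepta-1,4,6-trien-3-one, isomer mixture at the 4,5 and 6,7 double bonds | Cc1ccc(-c2ccc(O[Si](C)(C)C(C)(C)C)cc2)c(C(=CC=CC(=O)/C=C/Cl)c2ccc(O[Si](C)(C)C(C)(C)C)cc2)c1C#Cc1ccc(O[Si](C)(C)C(C)(C)C)cc1 | intermediate (not isolated)
17 | 4-{[4'-hydroxy-3-[(4-hydroxyphenyl)ethynyl]-4-methylbiphenyl-2-yl](4-oxocyclohexa-2,5-dien-1-ylidene)methyl}cyclohexa-2,5-dien-1-one | Cc1ccc(-c2ccc(O)cc2)c(C(=C2C=CC(=O)C=C2)C2C=CC(=O)C=C2)c1C#Cc1ccc(O)cc1 | intermediate (not isolated)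
18 | selaginellin U, 4-{[4'-hydroxy-3-[(4-hydroxyphenyl)ethynyl]-4-methylbiphenyl-2-yl](4-hydroxyphenyl)methylidene}cyclohexa-2,5-dien-1-one | Cc1ccc(-c2ccc(O)cc2)c(C(=C2C=CC(=O)C=C2)c2ccc(O)cc2)c1C#Cc1ccc(O)cc1 | target

**Step count and risks**

Total steps: 9. Longest linear sequence: 8 (steps 1–7 and 9); step 8 is a one-step side branch.

Steps most likely to fail:

1. Step 9 (proposed new method). The acid chloride may be taken up at a silyl ether oxygen or at the electron-rich alkyne instead of the diene terminus, or the diene may oligomerise under the Lewis acid. After unmasking, the phenoxide oxygen may attack the chlorovinyl ketone of a second molecule, or hydroxide from wet fluoride may replace chloride and give an enolate that no longer closes. The fallback uses known chemistry, sets out from ketone 11 and returns at 18. Aryllithium 9 (from 8 as in step 4) is added to 11 in THF (−78 °C → rt) to give the tetrakis-silylated triarylmethanol F1. TBAF in THF then gives the tetraphenol carbinol F2, which on mildly acidic work-up ionises with the help of a para-hydroxy group and loses water to give 18.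

2. Step 3. The aryl silyl ethers may be cleaved by the hot phosphate base, and oxidative addition into the C–Cl bond next to the crowded formyl/alkynyl region may be slow. The fallback sets out from chloride 5 and aryllithium 9 (made from 8 as in step 4) and returns at 7. Compound 9 is transmetalated with ZnCl2 in THF to [4-(tert-butyldimethylsilyloxy)phenyl]zinc chloride F3, which is joined to 5 by a base-free Negishi coupling (Pd(OAc)2, SPhos, THF, 60 °C) that tolerates the aldehyde.

3. Step 2. Oxidative addition at the doubly ortho-substituted C–Br bond may be sluggish, so that copper-mediated homocoupling of the electron-rich arylacetylene consumes 4. The fallback sets out from 3 and returns at 5, reversing the roles of the partners. Sonogashira coupling of 3 with the small, robust ethynyltrimethylsilane gives 6-chloro-3-methyl-2-[(trimethylsilyl)ethynyl]benzaldehyde F4. K2CO3 in MeOH gives 6-chloro-2-ethynyl-3-methylbenzaldehyde F5. A second Sonogashira coupling with the reactive iodide tert-butyl(4-iodophenoxy)dimethylsilane then gives 5.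

**Further compounds**

F1 | step 9 | (biaryl)bis[4-(tert-butyldimethylsilyloxy)phenyl]methanol | Cc1ccc(-c2ccc(O[Si](C)(C)C(C)(C)C)cc2)c(C(O)(c2ccc(O[Si](C)(C)C(C)(C)C)cc2)c2ccc(O[Si](C)(C)C(C)(C)C)cc2)c1C#Cc1ccc(O[Si](C)(C)C(C)(C)C)cc1
F2 | step 9 | {4'-hydroxy-3-[(4-hydroxyphenyl)ethynyl]-4-methylbiphenyl-2-yl}bis(4-hydroxyphenyl)methanol | Cc1ccc(-c2ccc(O)cc2)c(C(O)(c2ccc(O)cc2)c2ccc(O)cc2)c1C#Cc1ccc(O)cc1
F3 | step 3 | [4-(tert-butyldimethylsilyloxy)phenyl]zinc chloride | Cl[Zn]c1ccc(O[Si](C)(C)C(C)(C)C)cc1
F4 | step 2 | 6-chloro-3-methyl-2-[(trimethylsilyl)ethynyl]benzaldehyde | Cc1ccc(Cl)c(C=O)c1C#C[Si](C)(C)C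
F5 | step 2 | 6-chloro-2-ethynyl-3-methylbenzaldehyde | Cc1ccc(Cl)c(C=O)c1C#C
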